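The route depends on closing ring A (C1, C2, C3, C4, C10) at the C2–C3 bond. The feature exploited is that C3, the carbinol carbon without hydrogen, and oxygenated C1 are separated only by C2. A carbene centre on C2, next to a C1 carbonyl, therefore has the C3–H bond of an open-chain silyl ether within reach of a five-ring transition state. One operation forms C2–C3, closes ring A, and turns a secondary carbinol set by hydrogenation into the tertiary C3 centre with retention. The precursor is an acyclic α-diazo ketone that already holds C3, C4 and quaternary C10, with C5 and C8 as hydrogen-free ester carbons. Ring B is closed later by metathesis at C6=C7.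

Key step: step 14

Atom labels: ring A = C1 (OAc), C2, C3 (OH, isopropyl), C4, C10 (CH3). Ring B = C4, C5 (O-aroyl), C6, C7 (CH3), C8 (C=O), C9, C10. In these labels the target is (1S,3R,4R,5R,10S). TBS = tert-butyldimethylsilyl, TES = triethylsilyl, TCE = 2,2,2-trichloroethyl.
Assumption: the C6=C7 double bond, written without geometry, is the Z alkene that a seven-membered ring requires.

Step 1
Reactants: 1 methyl 4-methyl-3-oxopentanoate
Product: 2 methyl (3S)-3-hydroxy-4-methylpentanoate
Conditions: H2 (50 atm), RuCl2[(R)-BINAP] (0.1 mol%), MeOH, 50 °C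
Reagents that add atoms: none
Why: Noyori asymmetric hydrogenation of a β-keto ester, in which the ester carbonyl chelates divalent ruthenium and the (R)-BINAP ligand opens only one ketone face to hydride, which should give the (3S) alcohol, the future C3.

Step 2
Reactants: 2 methyl (3S)-3-hydroxy-4-methylpentanoate
Product: 3 methyl (3S)-3-(TBS-oxy)-4-methylpentanoate
Conditions: TBSOTf, 2,6-lutidine, CH2Cl2, 0 °C
Reagents that add atoms: tert-butyldimethylsilyl triflate, CC(C)(C)[Si](C)(C)OS(=O)(=O)C(F)(F)F
Why: Silylation of a hindered secondary alcohol with a silyl triflate, giving a non-chelating ether that later steers the Claisen step and makes C3–H electron-rich.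

Step 3
Reactants: 3 methyl (3S)-3-(TBS-oxy)-4-methylpentanoate
Product: 4 (3S)-3-(TBS-oxy)-4-methylpentanoic acid
Conditions: LiOH, THF/MeOH/H2O, rt; then 1 M HCl to pH 4, 0 °C
Reagents that add atoms: lithium hydroxide, [Li+].[OH-]
Why: Saponification of an unhindered methyl ester at room temperature, mild enough that the β-silyloxy group is not eliminated and C3 is not touched.

Step 4
Reactants: 5 tert-butyl(but-3-yn-1-yloxy)dimethylsilane
Product: 8 racemic (3E)-6-(TBS-oxy)-4-methylhex-3-en-2-ol, via alkenyl(dimethyl)alane 6 (not isolated), via lithium alkenylalanate 7 (not isolated)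
Conditions: Me3Al, Cp2ZrCl2 (20 mol%), CH2Cl2, 0 °C to rt, excess Me3Al removed in vacuo; nBuLi, hexane/THF, −78 °C; CH3CHO, −78 to 0 °C; then H2O
Reagents that add atoms: trimethylaluminium, C[Al](C)C; acetaldehyde, CC=O
Why: Negishi carboalumination adds CH3 and Al syn across the terminal alkyne with CH3 on the inner carbon, and the alanate adds to acetaldehyde with retention, so the CH3 on the future C10 ends cis to the carbinol carbon (E alkene); C8 travels as a silyl ether because an ester here would offer doubly activated C9–H bonds to LDA in step 7 and its dienolate would expel the carboxylate.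

Step 5
Reactants: 8 racemic (3E)-6-(TBS-oxy)-4-methylhex-3-en-2-ol
Product: 9 (2S,3E)-6-(TBS-oxy)-4-methylhex-3-en-2-ol
Conditions: immobilised Candida antarctica lipase B, vinyl acetate, MTBE, 30 °C, stopped near half conversion; chromatography
Reagents that add atoms: none
Why: Lipase-catalysed kinetic resolution by transesterification, in which the enzyme acylates the (R) enantiomer of methyl alkenyl carbinols much faster, so the (S) alcohol should stay behind and is separated from the acetate.

Step 6
Reactants: 4 (3S)-3-(TBS-oxy)-4-methylpentanoic acid; 9 (2S,3E)-6-(TBS-oxy)-4-methylhex-3-en-2-ol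
Product: 10 (2S,3E)-6-(TBS-oxy)-4-methylhex-3-en-2-yl (3S)-3-(TBS-oxy)-4-methylpentanoate
Conditions: DCC, DMAP (cat.), CH2Cl2, 0 °C to rt
Reagents that add atoms: none
Why: Steglich esterification under neutral conditions, which touches neither stereocentre nor the alkene geometry.

Step 7
Reactants: 10 (2S,3E)-6-(TBS-oxy)-4-methylhex-3-en-2-yl (3S)-3-(TBS-oxy)-4-methylpentanoate
Product: 13 (2S,3R,4E)-2-[(1R)-1-(TBS-oxy)-2-methylpropyl]-3-[2-(TBS-oxy)ethyl]-3-methylhex-4-enoic acid (3R,4S,10R in skeleton labels), via (E)-silyl ketene acetal 11 (not isolated), via trimethylsilyl ester 12 (not isolated)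
Conditions: TMSCl (present from the start), LDA, THF, −78 °C; then rt to 55 °C; then H2O, THF, rt
Reagents that add atoms: chlorotrimethylsilane, C[Si](C)(C)Cl (its SiMe3 group is in 11 and 12 only)
Why: Ireland–Claisen rearrangement, in which kinetic deprotonation in THF gives the (E)-silyl ketene acetal (C3 cis to the allyl oxygen) and the chair with the carbinol CH3 equatorial, enforced by allylic 1,3-strain with the cis CH3 on C10, passes the (S) carbinol configuration on to C10 and C4, while the allyl unit also meets the ketene acetal face anti to isopropyl (H inside, OTBS outside), so both controls should point to the C4–C10 bond with (4S,10R).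

Step 8
Reactants: 13 Claisen acid
Product: 14 tert-butyl ester of 13 (C5 ester)
Conditions: Me2NCH(OtBu)2, toluene, 80 °C
Reagents that add atoms: N,N-dimethylformamide di-tert-butyl acetal, CN(C)C(OC(C)(C)C)OC(C)(C)C
Why: Alkylative esterification through the carboxylate, which does not feel the crowding around C5 and runs under neutral conditions that spare both silyl ethers.

Step 9
Reactants: 14 tert-butyl ester of 13
Product: 15 C8 acid (14 with CH2CH2OTBS on C10 turned into CH2CO2H; 3R,4S,10R)
Conditions: CrO3, H2SO4, H2O, acetone, 0 °C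
Reagents that add atoms: water, O
Why: Jones oxidation, in which the aqueous acid frees the unhindered primary silyl ether and hexavalent chromium carries the alcohol straight to the acid, while the C3 silyl ether, shielded by isopropyl and C4, the tert-butyl ester and the alkene should survive the short exposure.

Step 10
Reactants: 15 C8 acid
Product: 16 TCE ester of 15 (C8 ester)
Conditions: Cl3CCH2OH, DCC, DMAP (cat.), CH2Cl2, rt
Reagents that add atoms: 2,2,2-trichloroethanol, OCC(Cl)(Cl)Cl
Why: Steglich esterification of the unhindered C8 acid, giving an electron-poor ester that can be removed later with zinc in the presence of acetate, aroyl ester and alkenes.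

Step 11
Reactants: 16 TCE ester
Product: 17 C1 aldehyde (16 with the propenyl group on C10 cleaved to CHO; 3R,4S,10S)
Conditions: O3, CH2Cl2, −78 °C; then PPh3, −78 °C to rt
Reagents that add atoms: ozone, [O-][O+]=O
Why: Ozonolysis with reductive work-up of the only alkene, giving an aldehyde on a quaternary carbon that cannot epimerise.

Step 12
Reactants: 17 C1 aldehyde
Product: 18 C1 acid (3R,4S,10S)
Conditions: NaClO2, NaH2PO4, 2-methylbut-2-ene, tBuOH/H2O, rt
Reagents that add atoms: sodium chlorite, [Na+].[O-]Cl=O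
Why: Pinnick oxidation, which is selective for the aldehyde and leaves silyl ether and both esters alone.

Step 13
Reactants: 18 C1 acid
Product: 20 α-diazo ketone N2CH–C1(=O)–C10(CH3)(CH2CO2TCE)–C4H(CO2tBu)–C3H(OTBS)–isopropyl (3R,4S,10S), via C1 acid chloride 19 (not isolated)
Conditions: Me2C=C(Cl)NMe2, CH2Cl2, 0 °C; then CH2N2 (excess), Et2O, 0 °C
Reagents that add atoms: 1-chloro-N,N,2-trimethylprop-1-en-1-amine, CC(C)=C(Cl)N(C)C (its Cl is in 19 only); diazomethane, C=[N+]=[N-]
Why: Acylation of diazomethane by an acid chloride (first stage of the Arndt–Eistert sequence), with the chloride made under neutral conditions so that the C5 tert-butyl ester should not close onto C1 as an anhydride, and with a second equivalent of diazomethane taking up the HCl.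

Step 14
Reactants: 20 α-diazo ketone
Product: 21 ring A cyclopentanone: C1 ketone, C3 with OTBS and isopropyl, C4 with CO2tBu, C10 with CH3 and CH2CO2TCE (3R,4S,10S; isopropyl, CO2tBu and CH3 on one face, OTBS and CH2CO2TCE on the other)
Conditions: Rh2(OAc)4 (1 mol%), CH2Cl2, reflux, slow addition of 20, high dilution
Reagents that add atoms: none
Why: Rh2(OAc)4 (divalent rhodium) takes N2 from 20 and leaves an electrophilic carbenoid at C2, which inserts into C3–H in a concerted three-centre event, the known 1,5 C–H insertion of α-diazo ketones into ether-activated methines. Ring A (C1, C2, C3, C4, C10) closes by this insertion through a five-membered cyclic transition state, and the new bond is C2–C3. C3 becomes the fully substituted carbinol carbon with retention, because carbon takes the place of hydrogen on the same face, so its configuration is the one fixed in step 1, and C4 and C10 are not touched. The step needs site selectivity over the isopropyl methine (six-membered ring), the silyl ether oxygen and the two ester carbonyl oxygens (ylides); no other C–H bond can be reached through a five-membered ring, since C5 and C8 bear no hydrogen and the hydrogens on C4, C9 and the C10 methyl group would mean a cyclobutanone, and C3–H is a methine made electron-rich by the silyloxy group. The bulky tert-butyl ester at C5 and the electron-poor TCE ester at C8 make the carbonyl oxygens poor ylide partners, and slow addition at high dilution holds back carbene dimers.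

Step 15
Reactants: 21 ring A cyclopentanone
Product: 22 β-hydroxy ketone (21 with free C3–OH; 3R,4S,10S)
Conditions: 48% aq. HF, MeCN, 0 °C to rt
Reagents that add atoms: none
Why: Acidic fluoride cleaves the tertiary silyl ether, and basic fluoride is avoided because 22 is a β-hydroxy ketone open to retro-aldol cleavage and elimination.

Step 16
Reactants: 22 β-hydroxy ketone
Product: 23 1,3-trans diol (C1–OH on the face of the C10 methyl group; 1S,3R,4S,10S)
Conditions: Me4NBH(OAc)3, MeCN/AcOH, −25 °C
Reagents that add atoms: none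
Why: Evans–Saksena reduction, in which the C3 hydroxyl displaces an acetate on boron and the bound hydride reaches the C1 carbonyl from the face on which that hydroxyl sits, which should give the 1,3-trans diol (1S) and leaves both esters alone.

Step 17
Reactants: 23 1,3-trans diol
Product: 24 C1 acetate (C3–OH free)
Conditions: Ac2O, DMAP (cat.), pyridine, rt
Reagents that add atoms: acetic anhydride, CC(=O)OC(C)=O
Why: DMAP-catalysed acetylation, which takes the secondary C1 hydroxyl while the tertiary, isopropyl-flanked C3 hydroxyl does not react.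

Step 18
Reactants: 24 C1 acetate
Product: 26 C5 acid with C3–OTES (1S,3R,4S,10S), via C5 triethylsilyl ester 25 (not isolated)
Conditions: TESOTf, 2,6-lutidine, CH2Cl2, 0 °C to rt; then MeOH, rt
Reagents that add atoms: triethylsilyl triflate, CC[Si](CC)(CC)OS(=O)(=O)C(F)(F)F
Why: Silyl triflate cleavage of a tert-butyl ester (O-silylation, loss of 2-methylpropene), which in the same operation caps the C3 hydroxyl against lactonisation onto C8 and conjugate addition later, while acetate and TCE ester cannot lose a stabilised cation and stay, and methanol then frees the acid from its silyl ester.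

Step 19
Reactants: 26 C5 acid
Product: 28 C5 vinyl ketone (C4–C(=O)–CH=CH2; 1S,3R,4S,10S), via C5 acid chloride 27 (not isolated)
Conditions: Me2C=C(Cl)NMe2, CH2Cl2, 0 °C to rt; then CH2=CHSnBu3, Pd2(dba)3 (3 mol%), P(2-furyl)3, THF, 45 °C
Reagents that add atoms: 1-chloro-N,N,2-trimethylprop-1-en-1-amine, CC(C)=C(Cl)N(C)C (its Cl is in 27 only); tributyl(vinyl)stannane, C=C[Sn](CCCC)(CCCC)CCCC
Why: Stille acylation, in which zerovalent palladium inserts into the acyl chloride far faster than it touches any ester, the conditions are neutral so that C4 should not epimerise, and C6 is brought in without a reducing agent that the acetate could not stand.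

Step 20
Reactants: 28 C5 vinyl ketone
Product: 29 C5 allylic alcohol (1S,3R,4R,5R,10S)
Conditions: NaBH4, CeCl3·7H2O, MeOH, −78 °C
Reagents that add atoms: none
Why: Luche 1,2-reduction under Felkin–Anh control, in which hydride should come in anti to the C4–C3 bond (C3 with OTES and isopropyl is the largest neighbour) with the carbonyl oxygen beside C10 and the vinyl group beside C4–H, which gives (5R).

Step 21
Reactants: 30 4-hydroxybenzoic acid
Product: 32 4-(TBS-oxy)benzoic acid, via bis-silylated acid 31 (not isolated)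
Conditions: TBSCl, imidazole, DMF, rt; then AcOH/THF/H2O, rt
Reagents that add atoms: tert-butyldimethylsilyl chloride, CC(C)(C)[Si](C)(C)Cl
Why: Exhaustive silylation followed by selective hydrolysis, since a silyl ester is far more labile to aqueous acid than an aryl silyl ether.

Step 22
Reactants: 29 C5 allylic alcohol; 32 4-(TBS-oxy)benzoic acid
Product: 33 C5 4-(TBS-oxy)benzoate
Conditions: DCC, DMAP, CH2Cl2, rt
Reagents that add atoms: none
Why: Steglich esterification of the only free hydroxyl with retention at C5, with the phenol masked so that the acid cannot acylate itself.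

Step 23
Reactants: 33 C5 4-(TBS-oxy)benzoate
Product: 34 C8 acid
Conditions: Zn dust, AcOH/THF, rt
Reagents that add atoms: none
Why: Reductive fragmentation of the TCE ester by zinc, which leaves acetate, allylic aroyl ester, vinyl group and both silyl ethers untouched.

Step 24
Reactants: 34 C8 acid
Product: 36 C8 isopropenyl ketone (C9H2–C(=O)–C(CH3)=CH2), via C8 acid chloride 35 (not isolated)
Conditions: Me2C=C(Cl)NMe2, CH2Cl2, 0 °C to rt; then CH2=C(CH3)MnCl [from CH2=C(CH3)MgBr, MnCl2·2LiCl, THF, 0 °C], −30 to 0 °C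
Reagents that add atoms: 1-chloro-N,N,2-trimethylprop-1-en-1-amine, CC(C)=C(Cl)N(C)C (its Cl is in 35 only); isopropenylmagnesium bromide, CC(=C)[Mg]Br
Why: Acylation of an organomanganese halide (divalent manganese), which reacts with acid chlorides but not with esters or the enone formed, and which avoids zerovalent palladium that could ionise the allylic aroyl ester.

Step 25
Reactants: 36 C8 isopropenyl ketone
Product: 37 protected target (trans-fused rings A and B, C3–OTES, aryl OTBS; 1S,3R,4R,5R,10S)
Conditions: second-generation Hoveyda–Grubbs catalyst (H2IMes)Cl2Ru=CH(C6H4-2-OiPr) (10 mol%), toluene, 80 °C, high dilution, argon sparge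
Reagents that add atoms: none
Why: Ring-closing metathesis of a vinyl group onto an isopropenyl ketone, a known way to 2-methylcycloalk-2-enones, in which the catalyst loads at the vinyl group, the seven-membered ring can only hold the Z alkene, and no stereocentre is touched.

Step 26
Reactants: 37 protected target
Product: 38 target CNP0087181.1 (1S,3R,4R,5R,10S)
Conditions: HF·pyridine, pyridine, THF, 0 °C to rt
Reagents that add atoms: none
Why: Buffered acidic fluoride removes the tertiary TES ether and the aryl TBS ether together, without the base that would endanger the acetate, the aroyl ester or the γ-acyloxy enone.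

Compound list
1 | methyl 4-methyl-3-oxopentanoate | CC(C)C(=O)CC(=O)OC | starting material
2 | methyl (3S)-3-hydroxy-4-methylpentanoate | COC(=O)C[C@H](O)C(C)C | intermediate
3 | methyl (3S)-3-(TBS-oxy)-4-methylpentanoate | COC(=O)C[C@H](O[Si](C)(C)C(C)(C)C)C(C)C | intermediate
4 | (3S)-3-(TBS-oxy)-4-methylpentanoic acid | OC(=O)C[C@H](O[Si](C)(C)C(C)(C)C)C(C)C | intermediate
5 | tert-butyl(but-3-yn-1-yloxy)dimethylsilane | C#CCCO[Si](C)(C)C(C)(C)C | starting material
6 | dimethyl[(1E)-4-(TBS-oxy)-2-methylbut-1-en-1-yl]alane | C[Al](C)/C=C(C)/CCO[Si](C)(C)C(C)(C)C | intermediate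
7 | lithium butyl(dimethyl)[(1E)-4-(TBS-oxy)-2-methylbut-1-en-1-yl]alanate | [Li+].CCCC[Al-](C)(C)/C=C(C)/CCO[Si](C)(C)C(C)(C)C | intermediate
8 | racemic (3E)-6-(TBS-oxy)-4-methylhex-3-en-2-ol | CC(O)/C=C(C)/CCO[Si](C)(C)C(C)(C)C | intermediate
9 | (2S,3E)-6-(TBS-oxy)-4-methylhex-3-en-2-ol | C[C@H](O)/C=C(C)/CCO[Si](C)(C)C(C)(C)C | intermediate
10 | (2S,3E)-6-(TBS-oxy)-4-methylhex-3-en-2-yl (3S)-3-(TBS-oxy)-4-methylpentanoate | C[C@H](OC(=O)C[C@H](O[Si](C)(C)C(C)(C)C)C(C)C)/C=C(C)/CCO[Si](C)(C)C(C)(C)C | intermediate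
11 | (E)-trimethylsilyl ketene acetal of 10 | C[C@H](O/C(O[Si](C)(C)C)=C\[C@H](O[Si](C)(C)C(C)(C)C)C(C)C)/C=C(C)/CCO[Si](C)(C)C(C)(C)C | intermediate
12 | trimethylsilyl ester of 13 | C/C=C/[C@@](C)(CCO[Si](C)(C)C(C)(C)C)[C@H](C(=O)O[Si](C)(C)C)[C@H](O[Si](C)(C)C(C)(C)C)C(C)C | intermediate
13 | (2S,3R,4E)-2-[(1R)-1-(TBS-oxy)-2-methylpropyl]-3-[2-(TBS-oxy)ethyl]-3-methylhex-4-enoic acid | C/C=C/[C@@](C)(CCO[Si](C)(C)C(C)(C)C)[C@H](C(=O)O)[C@H](O[Si](C)(C)C(C)(C)C)C(C)C | intermediate
14 | tert-butyl ester of 13 | C/C=C/[C@@](C)(CCO[Si](C)(C)C(C)(C)C)[C@H](C(=O)OC(C)(C)C)[C@H](O[Si](C)(C)C(C)(C)C)C(C)C | intermediate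
15 | C8 acid, (3R,4E)-3-[(1S,2R)-1-(tert-butoxycarbonyl)-2-(TBS-oxy)-3-methylbutyl]-3-methylhex-4-enoic acid | C/C=C/[C@@](C)(CC(=O)O)[C@H](C(=O)OC(C)(C)C)[C@H](O[Si](C)(C)C(C)(C)C)C(C)C | intermediate
16 | TCE ester of 15 | C/C=C/[C@@](C)(CC(=O)OCC(Cl)(Cl)Cl)[C@H](C(=O)OC(C)(C)C)[C@H](O[Si](C)(C)C(C)(C)C)C(C)C | intermediate
17 | C1 aldehyde (3R,4S,10S) | O=C[C@@](C)(CC(=O)OCC(Cl)(Cl)Cl)[C@H](C(=O)OC(C)(C)C)[C@H](O[Si](C)(C)C(C)(C)C)C(C)C | intermediate
18 | C1 acid (3R,4S,10S) | OC(=O)[C@@](C)(CC(=O)OCC(Cl)(Cl)Cl)[C@H](C(=O)OC(C)(C)C)[C@H](O[Si](C)(C)C(C)(C)C)C(C)C | intermediate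
19 | C1 acid chloride | ClC(=O)[C@@](C)(CC(=O)OCC(Cl)(Cl)Cl)[C@H](C(=O)OC(C)(C)C)[C@H](O[Si](C)(C)C(C)(C)C)C(C)C | intermediate
20 | acyclic α-diazo ketone (3R,4S,10S), precursor of the key step | [N-]=[N+]=CC(=O)[C@@](C)(CC(=O)OCC(Cl)(Cl)Cl)[C@H](C(=O)OC(C)(C)C)[C@H](O[Si](C)(C)C(C)(C)C)C(C)C | intermediate
21 | ring A cyclopentanone with C3–OTBS (3R,4S,10S), product of the key step | O=C1C[C@@](O[Si](C)(C)C(C)(C)C)(C(C)C)[C@@H](C(=O)OC(C)(C)C)[C@]1(C)CC(=O)OCC(Cl)(Cl)Cl | intermediate
22 | β-hydroxy ketone (3R,4S,10S) | O=C1C[C@@](O)(C(C)C)[C@@H](C(=O)OC(C)(C)C)[C@]1(C)CC(=O)OCC(Cl)(Cl)Cl | intermediate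
23 | 1,3-trans diol (1S,3R,4S,10S) | O[C@H]1C[C@@](O)(C(C)C)[C@@H](C(=O)OC(C)(C)C)[C@]1(C)CC(=O)OCC(Cl)(Cl)Cl | intermediate
24 | C1 acetate | CC(=O)O[C@H]1C[C@@](O)(C(C)C)[C@@H](C(=O)OC(C)(C)C)[C@]1(C)CC(=O)OCC(Cl)(Cl)Cl | intermediate
25 | C3 TES ether, C5 TES ester | CC(=O)O[C@H]1C[C@@](O[Si](CC)(CC)CC)(C(C)C)[C@@H](C(=O)O[Si](CC)(CC)CC)[C@]1(C)CC(=O)OCC(Cl)(Cl)Cl | intermediate
26 | C5 acid with C3–OTES | CC(=O)O[C@H]1C[C@@](O[Si](CC)(CC)CC)(C(C)C)[C@@H](C(=O)O)[C@]1(C)CC(=O)OCC(Cl)(Cl)Cl | intermediate
27 | C5 acid chloride | CC(=O)O[C@H]1C[C@@](O[Si](CC)(CC)CC)(C(C)C)[C@@H](C(=O)Cl)[C@]1(C)CC(=O)OCC(Cl)(Cl)Cl | intermediate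
28 | C5 vinyl ketone | CC(=O)O[C@H]1C[C@@](O[Si](CC)(CC)CC)(C(C)C)[C@@H](C(=O)C=C)[C@]1(C)CC(=O)OCC(Cl)(Cl)Cl | intermediate
29 | C5 allylic alcohol (1S,3R,4R,5R,10S) | CC(=O)O[C@H]1C[C@@](O[Si](CC)(CC)CC)(C(C)C)[C@@H]([C@H](O)C=C)[C@]1(C)CC(=O)OCC(Cl)(Cl)Cl | intermediate
30 | 4-hydroxybenzoic acid | OC(=O)c1ccc(O)cc1 | starting material
31 | tert-butyldimethylsilyl 4-(TBS-oxy)benzoate | CC(C)(C)[Si](C)(C)OC(=O)c1ccc(O[Si](C)(C)C(C)(C)C)cc1 | intermediate
32 | 4-(TBS-oxy)benzoic acid | OC(=O)c1ccc(O[Si](C)(C)C(C)(C)C)cc1 | intermediate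
33 | C5 4-(TBS-oxy)benzoate, C8 TCE ester | CC(=O)O[C@H]1C[C@@](O[Si](CC)(CC)CC)(C(C)C)[C@@H]([C@H](OC(=O)c2ccc(O[Si](C)(C)C(C)(C)C)cc2)C=C)[C@]1(C)CC(=O)OCC(Cl)(Cl)Cl | intermediate
34 | C8 acid | CC(=O)O[C@H]1C[C@@](O[Si](CC)(CC)CC)(C(C)C)[C@@H]([C@H](OC(=O)c2ccc(O[Si](C)(C)C(C)(C)C)cc2)C=C)[C@]1(C)CC(=O)O | intermediate
35 | C8 acid chloride | CC(=O)O[C@H]1C[C@@](O[Si](CC)(CC)CC)(C(C)C)[C@@H]([C@H](OC(=O)c2ccc(O[Si](C)(C)C(C)(C)C)cc2)C=C)[C@]1(C)CC(=O)Cl | intermediate
36 | C8 isopropenyl ketone | CC(=O)O[C@H]1C[C@@](O[Si](CC)(CC)CC)(C(C)C)[C@@H]([C@H](OC(=O)c2ccc(O[Si](C)(C)C(C)(C)C)cc2)C=C)[C@]1(C)CC(=O)C(C)=C | intermediate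
37 | protected target | CC(=O)O[C@H]1C[C@@](O[Si](CC)(CC)CC)(C(C)C)[C@H]2[C@H](OC(=O)c3ccc(O[Si](C)(C)C(C)(C)C)cc3)C=C(C)C(=O)C[C@]12C | intermediate
38 | CNP0087181.1 | CC(=O)O[C@H]1C[C@@](O)(C(C)C)[C@H]2[C@H](OC(=O)c3ccc(O)cc3)C=C(C)C(=O)C[C@]12C | target

Total step count: 26 (steps 4, 5 and 21 lie on side branches).
Longest linear sequence: 23 steps (1–3, 6–20, 22–26).

Steps most likely to fail

**Step 14.**
- What may go wrong: the singly stabilised carbenoid may be drawn off by attack of the silyl ether oxygen or an ester carbonyl oxygen (ylide formation), by insertion at the isopropyl methine, or by dimerisation, because the C3–H bond is crowded.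
- Fallback: it sets out from acid 18 and comes back at 21. It keeps the C2–C3 bond but changes the carbene class and the precursor.
- Acid 18 is activated with carbonyldiimidazole and homologated with Mg(O2CCH2CO2Me)2 to the methyl β-keto ester F1.
- Diazo transfer (4-acetamidobenzenesulfonyl azide, Et3N) gives the α-diazo-β-keto ester F2.
- Rh2(OAc)4 then generates a doubly stabilised, more discriminating carbenoid. This is the substrate class for which cyclopentanone formation by methine insertion is best established. It closes ring A to the C2 ester F3.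
- DMAP in wet toluene at 90 °C removes the extra ester by dealkoxycarbonylation and gives 21.

**Step 7.**
- What may go wrong: the ester enolate may lose silanolate by β-elimination, the ketene acetal geometry may erode, and the rearrangement may be slow at the crowded C4–C10 bond.
- Fallback: it sets out from alcohol 9 and comes back at acid 13. It forms C3–C4 by an aldol reaction instead.
- Acetylation of 9 gives the acetate F4.
- The Ireland–Claisen rearrangement of F4 (LDA, TMSCl) has no enolate geometry and no β-leaving group. It sets C10 by the same chirality transfer and gives the acid F5.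
- The pivaloyl mixed anhydride of F5 acylates lithiated (4S)-4-benzyl-1,3-oxazolidin-2-one to the imide F6.
- Bu2BOTf and Et3N, then isobutyraldehyde (Evans syn aldol), set C3 and C4 under auxiliary control in the adduct F7.
- TBSOTf gives the silyl ether F8, and LiOOH releases 13.

**Step 20.**
- What may go wrong: hydride may attack the C5 ketone with poor or reversed facial selectivity, since C3 and C10 are both fully substituted, and some conjugate reduction may occur.
- Fallback: it sets out from acid 26 (through its chloride 27) and comes back at 29.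
- LiAlH(OtBu)3 at −78 °C reduces 27 to the C5 aldehyde F9.
- CH2=CHMgBr (THF, −78 °C) then adds to F9.
- Vinyl and hydride have changed roles, so the same facial preference of the C4 environment now delivers the opposite C5 configuration. Whichever face the substrate favours, one of the two sequences should lead to 29.

Further compounds
F1 | step 14 | methyl β-keto ester (18 homologated: C1 ketone, C2H2, CO2Me) | COC(=O)CC(=O)[C@@](C)(CC(=O)OCC(Cl)(Cl)Cl)[C@H](C(=O)OC(C)(C)C)[C@H](O[Si](C)(C)C(C)(C)C)C(C)C
F2 | step 14 | α-diazo-β-keto ester | COC(=O)C(=[N+]=[N-])C(=O)[C@@](C)(CC(=O)OCC(Cl)(Cl)Cl)[C@H](C(=O)OC(C)(C)C)[C@H](O[Si](C)(C)C(C)(C)C)C(C)C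
F3 | step 14 | cyclopentanone 21 with CO2Me on C2 (C2 epimers and enol) | O=C1C(C(=O)OC)[C@@](O[Si](C)(C)C(C)(C)C)(C(C)C)[C@@H](C(=O)OC(C)(C)C)[C@]1(C)CC(=O)OCC(Cl)(Cl)Cl
F4 | step 7 | (2S,3E)-6-(TBS-oxy)-4-methylhex-3-en-2-yl acetate | C[C@H](OC(C)=O)/C=C(C)/CCO[Si](C)(C)C(C)(C)C
F5 | step 7 | (3S,4E)-3-[2-(TBS-oxy)ethyl]-3-methylhex-4-enoic acid | C/C=C/[C@@](C)(CCO[Si](C)(C)C(C)(C)C)CC(=O)O
F6 | step 7 | N-acyl (4S)-4-benzyl-1,3-oxazolidin-2-one of F5 | C/C=C/[C@@](C)(CCO[Si](C)(C)C(C)(C)C)CC(=O)N1[C@@H](Cc2ccccc2)COC1=O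
F7 | step 7 | syn aldol adduct (3R,4S,10R) | C/C=C/[C@@](C)(CCO[Si](C)(C)C(C)(C)C)[C@H](C(=O)N1[C@@H](Cc2ccccc2)COC1=O)[C@H](O)C(C)C
F8 | step 7 | TBS ether of F7 | C/C=C/[C@@](C)(CCO[Si](C)(C)C(C)(C)C)[C@H](C(=O)N1[C@@H](Cc2ccccc2)COC1=O)[C@H](O[Si](C)(C)C(C)(C)C)C(C)C
F9 | step 20 | C5 aldehyde | CC(=O)O[C@H]1C[C@@](O[Si](CC)(CC)CC)(C(C)C)[C@@H](C=O)[C@]1(C)CC(=O)OCC(Cl)(Cl)Cl
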